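**Retrosynthetic overview**
1. Target ⇒ hydroxyl-directed epoxidation (last) of a bicyclo[3.3.1]non-2-ene triol. Core numbering: C1 bridgehead C–OH, C2/C3 oxirane, C4 CHOH, C5 bridgehead CH, C6 CHOH, C7 CHN, C8 CH2, C9 C=O.
2. Ring B ⇒ intramolecular aldol (C5–C6) of a monocyclic keto aldehyde; amide ⇒ (E)-7-oxododec-2-enoic acid, made by Grignard acylation and cross-metathesis.
3. Ring A (2-hydroxy-2-alkylcyclohex-3-enone) ⇒ α-ketol ring expansion (1,2-alkenyl shift, five → six) of a 1-acylcyclopent-2-en-1-ol, run in the same flask as the sulfinimine Mannich addition that forms C7–C8 and sets C7.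
4. Acylcyclopentenol ⇒ (S)-4-hydroxycyclopentenone + ethyl vinyl ether (acetyl anion equivalent); C6–C7–N ⇒ sulfinimine of dimethoxyacetaldehyde.
5. Ring order: cyclopentene (bought) → ring A by ring expansion → ring B by aldol → oxirane.

Assumption: the silyl group and the work-up acids and bases are reagents; every carbon or nitrogen source of the target is a numbered starting material.

**Step 1**
Reactants: 1 5-bromopent-1-ene; 2 hexanoyl chloride
Product: 4 undec-1-en-6-one, via pent-4-enylmagnesium bromide 3 (not isolated)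
Conditions: Mg, THF, 23 °C; then 2, Fe(acac)3 (3 mol%), THF, −78 °C
Reagents that add atoms: none
Why: Fe(acac)3-catalysed Grignard acylation of an acid chloride is faster than addition to the ketone formed, so it stops at the ketone and leaves the terminal alkene alone; no stereocentre.

**Step 2**
Reactants: 4 undec-1-en-6-one; 5 acrylic acid
Product: 6 (E)-7-oxododec-2-enoic acid
Conditions: second-generation Grubbs catalyst (3 mol%), 5 (3 equiv), CH2Cl2, 40 °C
Reagents that add atoms: none
Why: Olefin cross-metathesis of a terminal alkene with an electron-poor acrylic partner gives the cross product as the E-enoic acid under thermodynamic control; the ketone is inert.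

**Step 3**
Reactants: 7 (R)-2-methylpropane-2-sulfinamide; 8 2,2-dimethoxyacetaldehyde
Product: 9 (R,E)-N-(2,2-dimethoxyethylidene)-2-methylpropane-2-sulfinamide
Conditions: CuSO4 (2.5 equiv), CH2Cl2, 23 °C
Reagents that add atoms: none
Why: Dehydrative condensation of a sulfinamide with an aldehyde gives the E-aldimine; the sulfur stereocentre comes unchanged from 7.

**Step 4**
Reactants: 10 (4S)-4-hydroxycyclopent-2-en-1-one
Product: 11 (4S)-4-(tert-butyldimethylsilyloxy)cyclopent-2-en-1-one
Conditions: t-BuMe2SiCl, imidazole, CH2Cl2, 0 → 23 °C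
Reagents that add atoms: tert-butyldimethylsilyl chloride CC(C)(C)[Si](C)(C)Cl
Why: Standard silyl ether formation; the C4 stereocentre (C4 of the target) is untouched.

**Step 5**
Reactants: 11 (4S)-4-(tert-butyldimethylsilyloxy)cyclopent-2-en-1-one; 12 ethyl vinyl ether
Product: 15 1-[(1R,4S)-4-(tert-butyldimethylsilyloxy)-1-hydroxycyclopent-2-en-1-yl]ethan-1-one, via 1-ethoxyvinyllithium 13 (not isolated), via ethoxyvinyl carbinol 14 (not isolated)
Conditions: 12, t-BuLi, THF, −78 → 0 °C; then 11, −78 °C; then aq. HCl (0.5 M), THF, 0 °C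
Reagents that add atoms: water O
Why: 1,2-Addition of the hard acyl-anion equivalent to the enone carbonyl takes place anti to the silyloxy group (OH cis to OSi, carbinol centre R), and mild acid hydrolysis of the enol ether gives the methyl ketone (an α-ketol).

**Step 6**
Reactants: 15 acetyl carbinol; 9 sulfinimine
Product: 17 (R)-N-[(2S)-3-[(1S,4S)-4-(tert-butyldimethylsilyloxy)-1-hydroxy-6-oxocyclohex-2-en-1-yl]-1,1-dimethoxypropan-2-yl]-2-methylpropane-2-sulfinamide, via β-sulfinamido ketone 16 (not isolated)
Conditions: LiN(SiMe3)2 (2.2 equiv), THF, −78 °C; 9, −78 °C; then Me2AlCl (2.2 equiv), −78 → 23 °C; aq. potassium sodium tartrate (KNaC4H4O6) work-up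
Reagents that add atoms: none
Why: Proposed new method: a one-flask sulfinimine Mannich addition/aluminium-templated α-ketol (acyloin) ring expansion, in which the methyl-ketone lithium enolate of the dianion of 15 adds to the Si face of the (R)-sulfinimine through the usual lithium-bridged chair (C7 set as S), Me2AlCl turns the tertiary lithium alkoxide into an O–AlMe2 alkoxide that chelates the new ketone (O–C–C=O syn-periplanar), and the sp2 ring carbon C2, the better migrating group and aligned with the carbonyl π*, shifts 1,2 from the carbinol carbon to the carbonyl carbon on its own face, so that the cyclopentenol becomes the six-membered α-hydroxy ketone with transfer of the carbinol configuration to C1 (OH cis to the C4 silyloxy group), driven by loss of cyclopentene strain and by removal of the ketone from the β-amino position (no retro-Mannich); the closest known reactions are the Lewis-acid or alkoxide-promoted α-ketol ring enlargement of 1-acylcyclopentanols (steroid D-homoannulation) and Mannich additions of ketone enolates to N-tert-butanesulfinyl aldimines.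

**Step 7**
Reactants: 17 ring-expanded sulfinamide; 6 (E)-7-oxododec-2-enoic acid
Product: 19 (E)-N-[(2S)-3-[(1S,4S)-4-(tert-butyldimethylsilyloxy)-1-hydroxy-6-oxocyclohex-2-en-1-yl]-1,1-dimethoxypropan-2-yl]-7-oxododec-2-enamide, via amine hydrochloride 18 (not isolated)
Conditions: HCl (1.25 M in MeOH, 3 equiv), 0 °C, 20 min; concentrate; then 6, EDC·HCl, HOBt (cat.), i-Pr2NEt, CH2Cl2, 0 → 23 °C
Reagents that add atoms: none
Why: Acidolysis of the N-sulfinyl group followed by carbodiimide amide coupling; the ammonium salt is freed into the pre-activated acid so that acylation outruns condensation of the γ-amino ketone, and no stereocentre is touched.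

**Step 8**
Reactants: 19 amide
Product: 21 (E)-N-[(1S,4R,5R,6R,7S)-1,4,6-trihydroxy-9-oxobicyclo[3.3.1]non-2-en-7-yl]-7-oxododec-2-enamide, via hydroxy aldehyde 20 (not isolated)
Conditions: CF3CO2H/H2O/THF (1:1:4), 0 → 23 °C; concentrate; then NaHCO3 buffer (pH 8)/THF, 23 °C
Reagents that add atoms: water O
Why: Acetal hydrolysis and desilylation, then intramolecular aldol addition in which the C9 ketone can enolise only toward C5 and attacks the aldehyde through a hydrogen-bonded chair with the amide equatorial, giving the axial C6 alcohol and the only possible (cis-bridged) C5 centre; if C4 scrambles by reversible β-elimination/oxa-Michael addition it returns to the exo alcohol.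

**Step 9**
Reactants: 21 bicyclic enone triol
Product: 22 target
Conditions: VO(acac)2 (5 mol%), t-BuOOH (1.5 equiv), CH2Cl2, 0 → 23 °C
Reagents that add atoms: tert-butyl hydroperoxide CC(C)(C)OO
Why: Hydroxyl-directed VO(acac)2/t-BuOOH epoxidation, in which vanadium is held by the two cis allylic hydroxyls (C1, C4) on the exo face and delivers oxygen syn to both, setting C2 and C3; the electron-poor enamide is not epoxidised.

**Compound list**
1 | 5-bromopent-1-ene | C=CCCCBr | starting material
2 | hexanoyl chloride | CCCCCC(=O)Cl | starting material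
3 | pent-4-enylmagnesium bromide | C=CCCC[Mg]Br | intermediate
4 | undec-1-en-6-one | C=CCCCC(=O)CCCCC | intermediate
5 | acrylic acid | C=CC(=O)O | starting material
6 | (E)-7-oxododec-2-enoic acid | CCCCCC(=O)CCC/C=C/C(=O)O | intermediate
7 | (R)-2-methylpropane-2-sulfinamide | CC(C)(C)[S@@](=O)N | starting material
8 | 2,2-dimethoxyacetaldehyde | COC(OC)C=O | starting material
9 | (R,E)-N-(2,2-dimethoxyethylidene)-2-methylpropane-2-sulfinamide | CC(C)(C)[S@@](=O)/N=C/C(OC)OC | intermediate
10 | (4S)-4-hydroxycyclopent-2-en-1-one | O=C1C=C[C@@H](O)C1 | starting material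
11 | (4S)-4-(tert-butyldimethylsilyloxy)cyclopent-2-en-1-one | O=C1C=C[C@@H](O[Si](C)(C)C(C)(C)C)C1 | intermediate
12 | ethyl vinyl ether | C=COCC | starting material
13 | 1-ethoxyvinyllithium | [Li]C(=C)OCC | intermediate
14 | (1R,4S)-4-(tert-butyldimethylsilyloxy)-1-(1-ethoxyethenyl)cyclopent-2-en-1-ol (OH cis to OSi) | C=C(OCC)[C@@]1(O)C[C@H](O[Si](C)(C)C(C)(C)C)C=C1 | intermediate
15 | 1-[(1R,4S)-4-(tert-butyldimethylsilyloxy)-1-hydroxycyclopent-2-en-1-yl]ethan-1-one (OH cis to OSi) | CC(=O)[C@@]1(O)C[C@H](O[Si](C)(C)C(C)(C)C)C=C1 | intermediate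
16 | (R)-N-[(2S)-4-[(1R,4S)-4-(tert-butyldimethylsilyloxy)-1-hydroxycyclopent-2-en-1-yl]-1,1-dimethoxy-4-oxobutan-2-yl]-2-methylpropane-2-sulfinamide | CC(C)(C)[S@@](=O)N[C@H](C(OC)OC)CC(=O)[C@@]1(O)C[C@H](O[Si](C)(C)C(C)(C)C)C=C1 | intermediate
17 | (R)-N-[(2S)-3-[(1S,4S)-4-(tert-butyldimethylsilyloxy)-1-hydroxy-6-oxocyclohex-2-en-1-yl]-1,1-dimethoxypropan-2-yl]-2-methylpropane-2-sulfinamide (OH cis to OSi) | CC(C)(C)[S@@](=O)N[C@H](C(OC)OC)C[C@@]1(O)C(=O)C[C@H](O[Si](C)(C)C(C)(C)C)C=C1 | intermediate
18 | (2S)-3-[(1S,4S)-4-(tert-butyldimethylsilyloxy)-1-hydroxy-6-oxocyclohex-2-en-1-yl]-1,1-dimethoxypropan-2-amine hydrochloride | Cl.N[C@H](C(OC)OC)C[C@@]1(O)C(=O)C[C@H](O[Si](C)(C)C(C)(C)C)C=C1 | intermediate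
19 | (E)-N-[(2S)-3-[(1S,4S)-4-(tert-butyldimethylsilyloxy)-1-hydroxy-6-oxocyclohex-2-en-1-yl]-1,1-dimethoxypropan-2-yl]-7-oxododec-2-enamide | CCCCCC(=O)CCC/C=C/C(=O)N[C@H](C(OC)OC)C[C@@]1(O)C(=O)C[C@H](O[Si](C)(C)C(C)(C)C)C=C1 | intermediate
20 | (E)-N-[(2S)-1-[(1S,4S)-1,4-dihydroxy-6-oxocyclohex-2-en-1-yl]-3-oxopropan-2-yl]-7-oxododec-2-enamide | CCCCCC(=O)CCC/C=C/C(=O)N[C@H](C=O)C[C@@]1(O)C(=O)C[C@H](O)C=C1 | intermediate
21 | (E)-N-[(1S,4R,5R,6R,7S)-1,4,6-trihydroxy-9-oxobicyclo[3.3.1]non-2-en-7-yl]-7-oxododec-2-enamide (C1-OH and C4-OH on the exo face of ring A; C6-OH axial and cis to the equatorial amide) | CCCCCC(=O)CCC/C=C/C(=O)N[C@H]1C[C@@]2(O)C(=O)[C@H]([C@H](O)C=C2)[C@H]1O | intermediate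
22 | (E)-N-[(1S,2S,3S,4S,5S,6R,7S)-2,3-epoxy-1,4,6-trihydroxy-9-oxobicyclo[3.3.1]nonan-7-yl]-7-oxododec-2-enamide | CCCCCC(=O)CCC/C=C/C(=O)N[C@H]1C[C@@]2(O)C(=O)[C@H]([C@H](O)[C@@H]3O[C@@H]32)[C@H]1O | target

**Totals**
Total steps: 9. Longest linear sequence: 6 steps (steps 4–9, from 10).

**Three steps most likely to fail**

Step 6 (the proposed Mannich/α-ketol ring expansion). The alkyl carbon C5 may migrate in place of the alkenyl carbon C2, the shift may go through the non-chelated rotamer (C1 epimer), or the silyl ether may be lost from the aluminium chelate. The fallback uses only known chemistry and makes ring A by phenol dearomatisation instead of ring expansion; it sets out from 8 (and uses 6) and comes back at 21. 2-Methylphenol F1 is doubly deprotonated (n-BuLi/KOt-Bu) and its benzylic carbanion is added to sulfinimine F7 (made from 8 under the step 3 conditions, with tert-butanesulfinamide of the sense that gives the 2S adduct) to give the phenolic sulfinamide F2. HCl/MeOH and then EDC coupling with 6 give the phenolic amide F3. Hydroxylative dearomatisation at the alkylated ortho carbon with stabilised 2-iodoxybenzoic acid, followed by Na2S2O4 work-up, gives the ortho-quinol dienone F4, whose C1 epimer is separated. Acetal hydrolysis (CF3CO2H/H2O) and then pH 8 buffer bring about oxa-Michael addition of water at C4 and aldol closure to 21.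

Step 8 (hydrolysis/aldol). The β-oxygenated ketone may eliminate to the dienone and dimerise or aromatise, the aldehyde may rest as the spiro-lactol, or C6 may form as the equatorial alcohol. The fallback sets out from 19 and comes back at the target 22. 19 is first epoxidised with VO(acac)2/t-BuOOH, directed by the tertiary C1 hydroxyl, to the epoxy ketone F6, which can no longer give a dienone or a phenol. The same acid hydrolysis/desilylation and buffered aldol closure are then run on F6 and give 22 directly.

Step 7 (N–S cleavage/acylation). The free γ-amino ketone may close to a cyclic imine before it is acylated, and the silyl ether may be lost in HCl/MeOH. The fallback sets out from 17 and comes back at 21. 17 is treated with aqueous HCl (2 M)/THF, so that the sulfinyl, acetal and silyl groups leave while nitrogen stays protonated and ring B closes by acid-mediated aldol, giving the bicyclic amino triol hydrochloride F5. The rigid amine, which cannot reach C9, is then acylated chemoselectively on nitrogen with 6 (EDC, HOBt, NaHCO3) to give 21.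

**Further compounds**
F1 | step 6 | 2-methylphenol | Cc1ccccc1O
F2 | step 6 | N-[(2S)-1-(2-hydroxyphenyl)-3,3-dimethoxypropan-2-yl]-2-methylpropane-2-sulfinamide | CC(C)(C)S(=O)N[C@H](C(OC)OC)Cc1ccccc1O
F3 | step 6 | (E)-N-[(2S)-1-(2-hydroxyphenyl)-3,3-dimethoxypropan-2-yl]-7-oxododec-2-enamide | CCCCCC(=O)CCC/C=C/C(=O)N[C@H](C(OC)OC)Cc1ccccc1O
F4 | step 6 | (E)-N-[(2S)-3-[(1S)-1-hydroxy-6-oxocyclohexa-2,4-dien-1-yl]-1,1-dimethoxypropan-2-yl]-7-oxododec-2-enamide | CCCCCC(=O)CCC/C=C/C(=O)N[C@H](C(OC)OC)C[C@@]1(O)C(=O)C=CC=C1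
F5 | step 7 | (1S,4R,5R,6R,7S)-7-amino-1,4,6-trihydroxybicyclo[3.3.1]non-2-en-9-one hydrochloride | Cl.N[C@H]1C[C@@]2(O)C(=O)[C@H]([C@H](O)C=C2)[C@H]1O
F6 | step 8 | 2,3-epoxide of 19 with the oxirane cis to the C1 hydroxyl and the C4 silyloxy group | CCCCCC(=O)CCC/C=C/C(=O)N[C@H](C(OC)OC)C[C@@]1(O)C(=O)C[C@H](O[Si](C)(C)C(C)(C)C)[C@@H]2O[C@@H]21
F7 | step 6 | (E)-N-(2,2-dimethoxyethylidene)-2-methylpropane-2-sulfinamide (one enantiomer; sulfur stereochemistry not shown here or in F2) | CC(C)(C)S(=O)/N=C/C(OC)OC
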